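# Proposed total synthesis of CNP0201582.1: a 3',3'''-linked (2S)-naringenin–(2R,3R)-aromadendrin dimer

## Analysis of the target

The target is a biflavonoid: a (2S)-5,7,4'-trihydroxyflavanone unit and a (2R,3R)-3,5,7,4'-tetrahydroxyflavanone unit, joined by a biaryl bond between the ring B carbons ortho to the two 4'-hydroxyls (C3'–C3'''). It has three stereocentres: C2 of the flavanone half, and C2'' and C3'' of the dihydroflavonol half. The two C2 atoms have the same spatial sense; the descriptor changes from S to R only because the C3'' hydroxyl changes the priorities. The C3'' hydroxyl is trans to the C2'' aryl group. Apart from this one hydroxyl the molecule is C2-symmetric, and the biaryl axis carries only two ortho substituents, so it is not a stereogenic element. Both C2 centres are benzylic ethers β to a ketone and can be lost by retro-oxa-Michael ring opening under base or strong acid; the dihydroflavonol half is also easily dehydrogenated or epimerised at C3''. The difficulty is to build two identical rings C enantioselectively on a biaryl and then to tell the halves apart by a single oxygen atom. The strategy rests on C3 of each ring C, which lies between the bonds O1–C2 and C3–C4. If C3 carries a formyl group for a time, C2–C3–CHO is the skeleton of a cinnamaldehyde, so C2 can be made electrophilic and C3 nucleophilic by amine catalysis, while O1, C4 and ring A come from a salicylaldehyde.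

## Retrosynthetic reasoning

**Protecting groups.** The six phenols of target 14 are masked as benzyl ethers in 13. Benzyl is chosen because it survives amine catalysis, rhodium, osmium, quinone oxidation and one-electron reduction, and it is removed last by neutral hydrogenolysis, which does not endanger C2 or C3''. The C3'' hydroxyl stays free.

**The one oxygen that breaks the symmetry.** Compound 13 differs from the C2-symmetric bis(dihydroflavonol) 12 only by one C3–O bond. Cutting here means every earlier step acts twice on a symmetric molecule, and the C3 hydroxyl is introduced with full stereocontrol before one copy is removed. The forward reaction must reduce one α-hydroxy ketone and leave the other. This is a statistical event at two equivalent, independent sites, so unreacted 12 is recycled.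

**Oxidation pattern of ring C.** In 12 the C4 carbonyl and the trans C3 hydroxyl are traced to the C3=C4 double bond of bis(2H-chromene) 10 through tetraol 11. The two C–O bonds are cut together because syn-dihydroxylation anti to the C2 aryl group gives the 2,3-trans relationship by substrate control. The forward oxidation then only has to distinguish the benzylic C4 carbinol from the C3 carbinol.

**The temporary carbon.** Bis(chromene) 10 is derived from bis(chromene-3-carbaldehyde) 9 by putting a formyl group back on each C3. This adds a carbon that the target does not contain, but it is what turns ring C into the product of an iminium–enamine annulation. The forward step is a rhodium-mediated decarbonylation that must leave C2 and the double bond position untouched.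

**Key disconnection.** In 9 the bonds O1–C2 and C3–C4 of both rings C are cut. This gives bis(enal) 5 and two molecules of salicylaldehyde 7. The cut is made here because C2 becomes the β-carbon of an enal, where a chiral secondary amine controls the face of attack, and C4 becomes an aryl aldehyde carbon that traps the enamine. One operation thus forms two rings, four skeletal bonds and both C2 centres from achiral components.

**The bis(enal).** Compound 5 is cut at both C=C bonds to dialdehyde 3 and ylide 4 (twofold Wittig reaction). Dialdehyde 3 is cut at the biaryl bond to two molecules of bromide 2, which comes from phenol 1 by O-benzylation. The homocoupling uses the symmetry of the biaryl.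

**The salicylaldehyde.** Compound 7 comes from trihydroxybenzaldehyde 6 by twofold O-benzylation. The hydrogen-bonded ortho hydroxyl is left free and later becomes O1.

## Alternatives that were turned down

**Alternative 1: rings B by pyrone cycloaddition.**
- Disconnection: each ring B is cut at C2'–C3' and C4'–C5'.
- Key step: two molecules of methyl coumalate A1 undergo inverse-electron-demand Diels–Alder reactions with the two ketene acetal double bonds of the succinate-derived bis(ketene acetal) A2. Decarboxylative cycloreversion and loss of the silyloxy groups give biaryl diester A3.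
- For: the arene synthesis is regiochemically unambiguous and metal-free, uses cheap symmetrical inputs, and places the oxygen, the biaryl bond and the carbonyl carbon correctly. Its key step has fewer selectivity questions than the one chosen here.
- Against: it spends the strategic step on the one part of the target that is easy, since biaryl 3 comes from 2 in a single catalytic homocoupling. A3 has no ring C and no stereocentre. Its esters need redox adjustment, and its methyl ethers would have to be exchanged or removed at the end under conditions that threaten C2.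
- Comparison: the chosen route places its risk where two rings and two stereocentres are gained; this alternative still needs a second, unsolved key step.

**Alternative 2: double ring-closing metathesis.**
- Disconnection: C3=C4 of both rings C.
- Key step: the bis(allyl aryl ether) A4, carrying an ortho 1-silyloxyvinyl group on each ring A, is closed twice with second-generation Grubbs catalyst RuCl2(CHPh)(H2IMes)(PCy3) to bis(enol silane) A5.
- For: A5 is at the right oxidation level. Hydrolysis of an enol silane gives a flavanone and Rubottom oxidation gives a trans-3-hydroxyflavanone, so no carbon is added and removed, no stoichiometric rhodium is needed, and the end game is shorter. On this point it is stronger than the chosen route.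
- Against: metathesis creates no stereocentre. Both C2 centres must already be present in A4 as enantioenriched, doubly activated (allylic and benzylic) aryl ethers of a hindered, hydrogen-bonded phenol. Such ethers are prone to ionisation, to SN2' scrambling during their formation and to Claisen rearrangement on heating. Closing a trisubstituted enol silane next to a 5-benzyloxy group twice is also demanding.
- Comparison: the chosen route sets both C2 centres by asymmetric catalysis in the ring-forming step itself, from achiral compounds. The desymmetrisation is statistical in both routes.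

**Alternative 3: double conjugate arylation of chromones.**
- Disconnection: C2–C1' and C2''–C1''' (no ring formation).
- Key step: diboronic acid A6 adds twice to chromone A7 under a chiral monovalent rhodium catalyst ([RhCl(C2H4)2]2 with a chiral diene ligand) to give hexabenzyl binaringenin A8.
- For: it is the shortest way to a flavanone-level dimer, the reaction type is well established, and ring A and ring C are bought ready-made. On step economy up to A8 it is stronger than the chosen route.
- Against: A7 is a vinylogous ester further deactivated by two alkoxy donors. The flavanone products can ring-open under the basic aqueous conditions of the arylation. The electron-rich A6 is prone to protodeboronation. Above all, A8 lacks the C3'' oxygen: it would have to be introduced at one half through a flavanone enolate or enol ether, the intermediates through which C2 is lost, with C3'' set only by substrate control.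
- Comparison: the chosen route keeps a C3=C4 double bond after the key step, so the C3 hydroxyl is installed by a stereospecific dihydroxylation and one copy is then removed, without ever enolising a flavanone under basic conditions.

Key step: step 5

## Assumptions

- The sense of induction in step 5 is assigned from the usual shielding model of diarylprolinol silyl ether iminium ions, which calls for the (S)-catalyst. If the sense were opposite, the (R)-catalyst would be used with no other change.
- The 2,2'-dioxygenated biaryl axis is taken as freely rotating at room temperature.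

## Route

**Step 1**
Reactants: 1 3-bromo-4-hydroxybenzaldehyde
Product: 2 4-(benzyloxy)-3-bromobenzaldehyde
Conditions: BnBr, K2CO3, DMF, rt
Reagents that add atoms: benzyl bromide, BrCc1ccccc1
Why: Williamson ether synthesis; the phenoxide, acidified by the para formyl and ortho bromo groups, is alkylated on oxygen and the aldehyde is inert to K2CO3.

**Step 2**
Reactants: 2 4-(benzyloxy)-3-bromobenzaldehyde (two molecules)
Product: 3 6,6'-bis(benzyloxy)biphenyl-3,3'-dicarbaldehyde
Conditions: NiCl2(PPh3)2 (10 mol%), PPh3, Zn, Et4NI, THF, 50 °C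
Reagents that add atoms: none
Why: Nickel-catalysed reductive homocoupling of an aryl bromide; zerovalent nickel formed by zinc reduction inserts into C–Br and the biaryl is released by reductive elimination, and the method tolerates aryl aldehydes and ethers while each ring has only one ortho substituent.

**Step 3**
Reactants: 3 6,6'-bis(benzyloxy)biphenyl-3,3'-dicarbaldehyde; 4 (triphenylphosphoranylidene)acetaldehyde (2.4 equiv)
Product: 5 (2E,2'E)-3,3'-[6,6'-bis(benzyloxy)biphenyl-3,3'-diyl]bis(prop-2-enal)
Conditions: toluene, 80 °C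
Reagents that add atoms: none
Why: Twofold Wittig olefination with a stabilised ylide, which gives the (E)-enals; the ylide reacts faster with the aryl aldehyde than with the conjugated enal formed, so homologation stops after two carbons when the excess is kept small.

**Step 4**
Reactants: 6 2,4,6-trihydroxybenzaldehyde
Product: 7 4,6-bis(benzyloxy)-2-hydroxybenzaldehyde
Conditions: BnBr (2.05 equiv), K2CO3, DMF, 0 °C to rt
Reagents that add atoms: benzyl bromide, BrCc1ccccc1
Why: Regioselective Williamson etherification; the para hydroxyl and one ortho hydroxyl are alkylated, while the last ortho hydroxyl is held in a hydrogen bond to the formyl oxygen and is far less nucleophilic.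

**Step 5**
Reactants: 5 (2E,2'E)-3,3'-[6,6'-bis(benzyloxy)biphenyl-3,3'-diyl]bis(prop-2-enal); 7 4,6-bis(benzyloxy)-2-hydroxybenzaldehyde (2.4 equiv)
Product: 9 2,2'-[6,6'-bis(benzyloxy)biphenyl-3,3'-diyl]bis[(2R)-5,7-bis(benzyloxy)-2H-chromene-3-carbaldehyde], via mono-chromene enal 8 (not isolated)
Conditions: (S)-2-[diphenyl(trimethylsilyloxy)methyl]pyrrolidine (20 mol% per enal), 2-nitrobenzoic acid (20 mol% per enal), 4 Å MS, toluene, rt
Reagents that add atoms: none
Why: The secondary amine condenses with each enal of 5 to an (E)-configured s-trans iminium ion, the phenol oxygen of 7 adds to the β-carbon (the future C2), the resulting enamine attacks the neighbouring formyl group of the same arene (C3–C4), and dehydration followed by hydrolysis releases the enal and the catalyst; the sequence runs first to 8 and then again at the second enal. The closest known reaction type is the diarylprolinol silyl ether-catalysed domino oxa-Michael–aldol condensation of salicylaldehydes with cinnamaldehydes to 2-aryl-2H-chromene-3-carbaldehydes. Each ring C is closed by a 6-exo-trig aldol addition of the enamine to the aryl aldehyde, after the intermolecular C–O bond has tethered the partners. Each C2 centre is set by the catalyst: the diphenyl(trimethylsilyloxy)methyl group of the (S)-amine covers the Re face of the β-carbon, so oxygen adds to the Si face, which corresponds to the configuration of 14 at both C2 atoms. The oxa-Michael addition is reversible and only the aldol condensation, made irreversible by loss of water to the sieves, carries the adduct forward, so the step needs face selectivity that survives this equilibration, O- rather than C-attack of the phenol, and 1,4- rather than 1,2-addition. The substrates secure this: the two enals sit on different rings of a freely rotating biaryl and react independently under catalyst control, the formyl group of 7 deactivates its ring towards Friedel–Crafts attack, and its position ortho to the phenol means only the O-adduct can cyclise. Because two independent catalyst-controlled events are combined, a wrong addition at one site ends up mainly in the meso diastereomer, which is separable, so the homochiral 9 should be enriched in enantiomeric purity. The electron-rich, doubly ortho-substituted aldehyde of 7 will make the aldol step slower than with simple salicylaldehydes, which is why an acid co-catalyst and a drying agent are used.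

**Step 6**
Reactants: 9 2,2'-[6,6'-bis(benzyloxy)biphenyl-3,3'-diyl]bis[(2R)-5,7-bis(benzyloxy)-2H-chromene-3-carbaldehyde]
Product: 10 2,2'-[6,6'-bis(benzyloxy)biphenyl-3,3'-diyl]bis[(2S)-5,7-bis(benzyloxy)-2H-chromene]
Conditions: RhCl(PPh3)3 (2.3 equiv), toluene, 110 °C, Ar, dark
Reagents that add atoms: none
Why: Tsuji–Wilkinson decarbonylation of an α,β-unsaturated aldehyde; the formyl C–H adds oxidatively to monovalent rhodium, carbon monoxide de-inserts to a vinyl rhodium hydride and reductive elimination gives the C3–H bond without moving the double bond or touching C2 (the descriptor changes to S only because the priorities change), and the rhodium is used stoichiometrically because RhCl(CO)(PPh3)2 does not turn over at this temperature.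

**Step 7**
Reactants: 10 2,2'-[6,6'-bis(benzyloxy)biphenyl-3,3'-diyl]bis[(2S)-5,7-bis(benzyloxy)-2H-chromene]
Product: 11 2,2'-[6,6'-bis(benzyloxy)biphenyl-3,3'-diyl]bis[(2R,3S,4S)-5,7-bis(benzyloxy)-3,4-dihydro-2H-chromene-3,4-diol]
Conditions: OsO4 (5 mol%), NMO, acetone/H2O, 0 °C to rt; Na2SO3
Reagents that add atoms: osmium tetroxide, O=[Os](=O)(=O)=O; N-methylmorpholine N-oxide, C[N+]1([O-])CCOCC1; water, O
Why: Upjohn dihydroxylation; OsO4 adds suprafacially to the electron-rich styrenic C3=C4 bond from the face opposite to the C2 aryl group, so substrate control by C2 sets C3 and C4 as the 2,3-trans-3,4-cis diol in both halves.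

**Step 8**
Reactants: 11 2,2'-[6,6'-bis(benzyloxy)biphenyl-3,3'-diyl]bis[(2R,3S,4S)-5,7-bis(benzyloxy)-3,4-dihydro-2H-chromene-3,4-diol]
Product: 12 2,2'-[6,6'-bis(benzyloxy)biphenyl-3,3'-diyl]bis[(2R,3R)-5,7-bis(benzyloxy)-3-hydroxy-2,3-dihydro-4H-chromen-4-one]
Conditions: DDQ (2.3 equiv), NaHCO3 (solid), CH2Cl2, 0 °C to rt
Reagents that add atoms: none
Why: DDQ oxidation of an electron-rich benzylic alcohol by hydride abstraction from C4–H, which is activated by the ortho and para alkoxy groups of ring A, whereas the C3 carbinol is not benzylic; the ketone formed deactivates ring A, so the reaction stops at the α-hydroxy ketone with C2 and C3 unchanged.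

**Step 9**
Reactants: 12 2,2'-[6,6'-bis(benzyloxy)biphenyl-3,3'-diyl]bis[(2R,3R)-5,7-bis(benzyloxy)-3-hydroxy-2,3-dihydro-4H-chromen-4-one]
Product: 13 (2R,3R)-5,7-bis(benzyloxy)-2-{6,6'-bis(benzyloxy)-3'-[(2S)-5,7-bis(benzyloxy)-4-oxo-3,4-dihydro-2H-chromen-2-yl]biphenyl-3-yl}-3-hydroxy-2,3-dihydro-4H-chromen-4-one
Conditions: SmI2 (2.1 equiv, slow addition), THF/MeOH, −78 °C; unreacted 12 recovered and resubmitted
Reagents that add atoms: none
Why: SmI2 reductive cleavage of an α-hydroxy ketone; two single-electron transfers via the ketyl expel the C3 oxygen and give a samarium enolate that methanol protonates at −78 °C before it can open ring C, so C2 of the new flavanone half is kept. With reductant for one site only, the two equivalent halves react statistically and the reaction is stopped at partial conversion.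

**Step 10**
Reactants: 13 (2R,3R)-5,7-bis(benzyloxy)-2-{6,6'-bis(benzyloxy)-3'-[(2S)-5,7-bis(benzyloxy)-4-oxo-3,4-dihydro-2H-chromen-2-yl]biphenyl-3-yl}-3-hydroxy-2,3-dihydro-4H-chromen-4-one
Product: 14 (2R,3R)-2-{3'-[(2S)-5,7-dihydroxy-4-oxo-3,4-dihydro-2H-chromen-2-yl]-6,6'-dihydroxybiphenyl-3-yl}-3,5,7-trihydroxy-2,3-dihydro-4H-chromen-4-one (CNP0201582.1)
Conditions: H2 (1 atm), Pd(OH)2/C, THF/MeOH, rt
Reagents that add atoms: none
Why: Catalytic hydrogenolysis of six aryl benzyl ethers under neutral conditions, which leaves the hydrogen-bonded aryl ketones, the C3'' hydroxyl and the three stereocentres untouched when stopped on consumption of the benzyl groups.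

## Compound list

1 | 3-bromo-4-hydroxybenzaldehyde | O=Cc1ccc(O)c(Br)c1 | starting material
2 | 4-(benzyloxy)-3-bromobenzaldehyde | O=Cc1ccc(OCc2ccccc2)c(Br)c1 | intermediate
3 | 6,6'-bis(benzyloxy)biphenyl-3,3'-dicarbaldehyde | O=Cc1ccc(OCc2ccccc2)c(-c2cc(C=O)ccc2OCc2ccccc2)c1 | intermediate
4 | (triphenylphosphoranylidene)acetaldehyde | O=CC=P(c1ccccc1)(c1ccccc1)c1ccccc1 | starting material
5 | (2E,2'E)-3,3'-[6,6'-bis(benzyloxy)biphenyl-3,3'-diyl]bis(prop-2-enal) | O=C/C=C/c1ccc(OCc2ccccc2)c(-c2cc(/C=C/C=O)ccc2OCc2ccccc2)c1 | intermediate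
6 | 2,4,6-trihydroxybenzaldehyde | O=Cc1c(O)cc(O)cc1O | starting material
7 | 4,6-bis(benzyloxy)-2-hydroxybenzaldehyde | O=Cc1c(O)cc(OCc2ccccc2)cc1OCc1ccccc1 | intermediate
8 | (2E)-3-{6,6'-bis(benzyloxy)-3'-[(2R)-5,7-bis(benzyloxy)-3-formyl-2H-chromen-2-yl]biphenyl-3-yl}prop-2-enal (mono-chromene enal) | O=C/C=C/c1ccc(OCc2ccccc2)c(-c2cc([C@H]3Oc4cc(OCc5ccccc5)cc(OCc5ccccc5)c4C=C3C=O)ccc2OCc2ccccc2)c1 | intermediate (not isolated)
9 | 2,2'-[6,6'-bis(benzyloxy)biphenyl-3,3'-diyl]bis[(2R)-5,7-bis(benzyloxy)-2H-chromene-3-carbaldehyde] | O=CC1=Cc2c(OCc3ccccc3)cc(OCc3ccccc3)cc2O[C@@H]1c1ccc(OCc2ccccc2)c(-c2cc([C@H]3Oc4cc(OCc5ccccc5)cc(OCc5ccccc5)c4C=C3C=O)ccc2OCc2ccccc2)c1 | intermediate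
10 | 2,2'-[6,6'-bis(benzyloxy)biphenyl-3,3'-diyl]bis[(2S)-5,7-bis(benzyloxy)-2H-chromene] | C1=Cc2c(OCc3ccccc3)cc(OCc3ccccc3)cc2O[C@@H]1c1ccc(OCc2ccccc2)c(-c2cc([C@H]3Oc4cc(OCc5ccccc5)cc(OCc5ccccc5)c4C=C3)ccc2OCc2ccccc2)c1 | intermediate
11 | 2,2'-[6,6'-bis(benzyloxy)biphenyl-3,3'-diyl]bis[(2R,3S,4S)-5,7-bis(benzyloxy)-3,4-dihydro-2H-chromene-3,4-diol] | O[C@H]1[C@@H](O)c2c(OCc3ccccc3)cc(OCc3ccccc3)cc2O[C@@H]1c1ccc(OCc2ccccc2)c(-c2cc([C@H]3Oc4cc(OCc5ccccc5)cc(OCc5ccccc5)c4[C@H](O)[C@@H]3O)ccc2OCc2ccccc2)c1 | intermediate
12 | 2,2'-[6,6'-bis(benzyloxy)biphenyl-3,3'-diyl]bis[(2R,3R)-5,7-bis(benzyloxy)-3-hydroxy-2,3-dihydro-4H-chromen-4-one] | O[C@H]1C(=O)c2c(OCc3ccccc3)cc(OCc3ccccc3)cc2O[C@@H]1c1ccc(OCc2ccccc2)c(-c2cc([C@H]3Oc4cc(OCc5ccccc5)cc(OCc5ccccc5)c4C(=O)[C@@H]3O)ccc2OCc2ccccc2)c1 | intermediate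
13 | (2R,3R)-5,7-bis(benzyloxy)-2-{6,6'-bis(benzyloxy)-3'-[(2S)-5,7-bis(benzyloxy)-4-oxo-3,4-dihydro-2H-chromen-2-yl]biphenyl-3-yl}-3-hydroxy-2,3-dihydro-4H-chromen-4-one | O=C1C[C@@H](c2ccc(OCc3ccccc3)c(-c3cc([C@H]4Oc5cc(OCc6ccccc6)cc(OCc6ccccc6)c5C(=O)[C@@H]4O)ccc3OCc3ccccc3)c2)Oc2cc(OCc3ccccc3)cc(OCc3ccccc3)c21 | intermediate
14 | (2R,3R)-2-{3'-[(2S)-5,7-dihydroxy-4-oxo-3,4-dihydro-2H-chromen-2-yl]-6,6'-dihydroxybiphenyl-3-yl}-3,5,7-trihydroxy-2,3-dihydro-4H-chromen-4-one (CNP0201582.1) | O=C1C[C@@H](c2ccc(O)c(-c3cc([C@H]4Oc5cc(O)cc(O)c5C(=O)[C@@H]4O)ccc3O)c2)Oc2cc(O)cc(O)c21 | target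

## Step count and risk

Total: 10 steps. Longest linear sequence: 9 steps (1, 2, 3, 5, 6, 7, 8, 9, 10); step 4 supplies the second component of the key step.

**Step 5 (key step).**
- Risk: the aldol closure onto the hindered, electron-rich formyl group may be slow. The reversible oxa-Michael adducts would then equilibrate, the second annulation would stay incomplete and face selectivity would erode. The homochiral product would also be hard to separate from the meso diastereomer and from half-reacted material.
- Fallback: the annulation is run on a monomer and the biaryl bond is made afterwards. It sets out from 2 and returns at 10. Wittig reaction of 2 with 4 gives (2E)-3-[4-(benzyloxy)-3-bromophenyl]prop-2-enal F1. F1 and 7 are combined under the same amine catalyst to (2R)-5,7-bis(benzyloxy)-2-[4-(benzyloxy)-3-bromophenyl]-2H-chromene-3-carbaldehyde F2, a single annulation event whose product can be enriched by crystallisation. Decarbonylation with RhCl(PPh3)3 gives (2S)-5,7-bis(benzyloxy)-2-[4-(benzyloxy)-3-bromophenyl]-2H-chromene F3. Two molecules of F3 are joined to 10 by a one-pot Miyaura borylation–Suzuki homocoupling (PdCl2(dppf), bis(pinacolato)diboron (0.5 equiv), KOAc, then aqueous K3PO4, dioxane, 80 °C).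

**Step 6.**
- Risk: at the temperature needed, the 2H-chromene may open and re-close electrocyclically, with partial loss of configuration at C2. The second formyl group may also react incompletely, and the double bond may migrate on rhodium.
- Fallback: the carbon is removed as carbon dioxide at room temperature. It sets out from 9 and returns at 10. Pinnick oxidation (NaClO2, NaH2PO4, 2-methyl-2-butene, t-BuOH/H2O) gives 2,2'-[6,6'-bis(benzyloxy)biphenyl-3,3'-diyl]bis[(2R)-5,7-bis(benzyloxy)-2H-chromene-3-carboxylic acid] F4. Bromodecarboxylation of this cinnamic-type acid (N-bromosuccinimide, LiOAc cat., MeCN/H2O, rt) gives 2,2'-[6,6'-bis(benzyloxy)biphenyl-3,3'-diyl]bis[(2R)-5,7-bis(benzyloxy)-3-bromo-2H-chromene] F5; the electrophile attacks C3 because the C4 cation is stabilised by ring A. Radical hydrodebromination (Bu3SnH, Et3B/air, toluene, rt) gives 10.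

**Step 9.**
- Risk: the two equivalent sites cannot be told apart, so reduction at neither, one or both sites will occur together. The pseudo-equatorial C3–O bond is poorly aligned with the ketyl, which may slow cleavage and allow ketone reduction. Slow protonation of the samarium enolate would allow ring opening and loss of C2.
- Fallback: the extra oxygen is never introduced on the flavanone half. It sets out from 10 and returns at 13. Dihydroxylation of 10 with a limiting amount of NMO (OsO4 cat.) gives (2R,3S,4S)-5,7-bis(benzyloxy)-2-{6,6'-bis(benzyloxy)-3'-[(2S)-5,7-bis(benzyloxy)-2H-chromen-2-yl]biphenyl-3-yl}-3,4-dihydro-2H-chromene-3,4-diol F6. Recovered 10 is recycled and doubly reacted material is 11 of the main line. Mukaiyama hydration of the remaining double bond (Co(acac)2, PhSiH3, O2, i-PrOH/THF, rt) puts the hydroxyl on the benzylic C4 and gives (2R,3S,4S)-5,7-bis(benzyloxy)-2-{6,6'-bis(benzyloxy)-3'-[(2S)-5,7-bis(benzyloxy)-4-hydroxy-3,4-dihydro-2H-chromen-2-yl]biphenyl-3-yl}-3,4-dihydro-2H-chromene-3,4-diol F7 as a mixture at the new C4. DDQ oxidation of both benzylic carbinols, as in step 8, gives 13.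

**Step 8.**
- Risk: the acidic hydroquinone formed may ionise the C4 carbinol before oxidation. Over-oxidation with dehydrogenation across C2–C3 would destroy both stereocentres.
- Fallback: the selectivity is moved from the oxidant to a protecting group. It sets out from 11 and returns at 12. Silylation of the equatorial C3 hydroxyls, which are less hindered than the pseudo-axial C4 hydroxyls next to the 5-benzyloxy group (TBSCl, imidazole, DMF), gives 2,2'-[6,6'-bis(benzyloxy)biphenyl-3,3'-diyl]bis[(2R,3S,4S)-5,7-bis(benzyloxy)-3-(tert-butyldimethylsilyloxy)-3,4-dihydro-2H-chromen-4-ol] F8. Dess–Martin oxidation (NaHCO3, CH2Cl2) gives 2,2'-[6,6'-bis(benzyloxy)biphenyl-3,3'-diyl]bis[(2R,3R)-5,7-bis(benzyloxy)-3-(tert-butyldimethylsilyloxy)-2,3-dihydro-4H-chromen-4-one] F9. Desilylation with HF·pyridine (THF, 0 °C), which is not basic, gives 12.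

## Further compounds

F1 | step 5 | (2E)-3-[4-(benzyloxy)-3-bromophenyl]prop-2-enal | O=C/C=C/c1ccc(OCc2ccccc2)c(Br)c1
F2 | step 5 | (2R)-5,7-bis(benzyloxy)-2-[4-(benzyloxy)-3-bromophenyl]-2H-chromene-3-carbaldehyde | O=CC1=Cc2c(OCc3ccccc3)cc(OCc3ccccc3)cc2O[C@@H]1c1ccc(OCc2ccccc2)c(Br)c1
F3 | step 5 | (2S)-5,7-bis(benzyloxy)-2-[4-(benzyloxy)-3-bromophenyl]-2H-chromene | C1=Cc2c(OCc3ccccc3)cc(OCc3ccccc3)cc2O[C@@H]1c1ccc(OCc2ccccc2)c(Br)c1
F4 | step 6 | 2,2'-[6,6'-bis(benzyloxy)biphenyl-3,3'-diyl]bis[(2R)-5,7-bis(benzyloxy)-2H-chromene-3-carboxylic acid] | OC(=O)C1=Cc2c(OCc3ccccc3)cc(OCc3ccccc3)cc2O[C@@H]1c1ccc(OCc2ccccc2)c(-c2cc([C@H]3Oc4cc(OCc5ccccc5)cc(OCc5ccccc5)c4C=C3C(=O)O)ccc2OCc2ccccc2)c1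
F5 | step 6 | 2,2'-[6,6'-bis(benzyloxy)biphenyl-3,3'-diyl]bis[(2R)-5,7-bis(benzyloxy)-3-bromo-2H-chromene] | BrC1=Cc2c(OCc3ccccc3)cc(OCc3ccccc3)cc2O[C@@H]1c1ccc(OCc2ccccc2)c(-c2cc([C@H]3Oc4cc(OCc5ccccc5)cc(OCc5ccccc5)c4C=C3Br)ccc2OCc2ccccc2)c1
F6 | step 9 | (2R,3S,4S)-5,7-bis(benzyloxy)-2-{6,6'-bis(benzyloxy)-3'-[(2S)-5,7-bis(benzyloxy)-2H-chromen-2-yl]biphenyl-3-yl}-3,4-dihydro-2H-chromene-3,4-diol | C1=Cc2c(OCc3ccccc3)cc(OCc3ccccc3)cc2O[C@@H]1c1ccc(OCc2ccccc2)c(-c2cc([C@H]3Oc4cc(OCc5ccccc5)cc(OCc5ccccc5)c4[C@H](O)[C@@H]3O)ccc2OCc2ccccc2)c1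
F7 | step 9 | (2R,3S,4S)-5,7-bis(benzyloxy)-2-{6,6'-bis(benzyloxy)-3'-[(2S)-5,7-bis(benzyloxy)-4-hydroxy-3,4-dihydro-2H-chromen-2-yl]biphenyl-3-yl}-3,4-dihydro-2H-chromene-3,4-diol (mixture at the new C4) | OC1C[C@@H](c2ccc(OCc3ccccc3)c(-c3cc([C@H]4Oc5cc(OCc6ccccc6)cc(OCc6ccccc6)c5[C@H](O)[C@@H]4O)ccc3OCc3ccccc3)c2)Oc2cc(OCc3ccccc3)cc(OCc3ccccc3)c21
F8 | step 8 | 2,2'-[6,6'-bis(benzyloxy)biphenyl-3,3'-diyl]bis[(2R,3S,4S)-5,7-bis(benzyloxy)-3-(tert-butyldimethylsilyloxy)-3,4-dihydro-2H-chromen-4-ol] | CC(C)(C)[Si](C)(C)O[C@H]1[C@@H](O)c2c(OCc3ccccc3)cc(OCc3ccccc3)cc2O[C@@H]1c1ccc(OCc2ccccc2)c(-c2cc([C@H]3Oc4cc(OCc5ccccc5)cc(OCc5ccccc5)c4[C@H](O)[C@@H]3O[Si](C)(C)C(C)(C)C)ccc2OCc2ccccc2)c1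
F9 | step 8 | 2,2'-[6,6'-bis(benzyloxy)biphenyl-3,3'-diyl]bis[(2R,3R)-5,7-bis(benzyloxy)-3-(tert-butyldimethylsilyloxy)-2,3-dihydro-4H-chromen-4-one] | CC(C)(C)[Si](C)(C)O[C@H]1C(=O)c2c(OCc3ccccc3)cc(OCc3ccccc3)cc2O[C@@H]1c1ccc(OCc2ccccc2)c(-c2cc([C@H]3Oc4cc(OCc5ccccc5)cc(OCc5ccccc5)c4C(=O)[C@@H]3O[Si](C)(C)C(C)(C)C)ccc2OCc2ccccc2)c1
A1 | alternative 1 | methyl coumalate (methyl 2-oxo-2H-pyran-5-carboxylate) | COC(=O)C1=COC(=O)C=C1
A2 | alternative 1 | 1,4-dimethoxy-1,4-bis(trimethylsilyloxy)buta-1,3-diene | COC(O[Si](C)(C)C)=CC=C(OC)O[Si](C)(C)C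
A3 | alternative 1 | dimethyl 6,6'-dimethoxybiphenyl-3,3'-dicarboxylate | COC(=O)c1ccc(OC)c(-c2cc(C(=O)OC)ccc2OC)c1
A4 | alternative 2 | 6,6'-bis(benzyloxy)-3,3'-bis{(1S)-1-[3,5-bis(benzyloxy)-2-(1-(tert-butyldimethylsilyloxy)vinyl)phenoxy]prop-2-en-1-yl}biphenyl | C=C[C@@H](c1ccc(OCc2ccccc2)c(-c2cc([C@H](C=C)Oc3cc(OCc4ccccc4)cc(OCc4ccccc4)c3C(=C)O[Si](C)(C)C(C)(C)C)ccc2OCc2ccccc2)c1)Oc1cc(OCc2ccccc2)cc(OCc2ccccc2)c1C(=C)O[Si](C)(C)C(C)(C)C
A5 | alternative 2 | 2,2'-[6,6'-bis(benzyloxy)biphenyl-3,3'-diyl]bis[(2S)-5,7-bis(benzyloxy)-4-(tert-butyldimethylsilyloxy)-2H-chromene] | CC(C)(C)[Si](C)(C)OC1=C[C@@H](c2ccc(OCc3ccccc3)c(-c3cc([C@H]4Oc5cc(OCc6ccccc6)cc(OCc6ccccc6)c5C(O[Si](C)(C)C(C)(C)C)=C4)ccc3OCc3ccccc3)c2)Oc2cc(OCc3ccccc3)cc(OCc3ccccc3)c21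
A6 | alternative 3 | 6,6'-bis(benzyloxy)biphenyl-3,3'-diboronic acid | OB(O)c1ccc(OCc2ccccc2)c(-c2cc(B(O)O)ccc2OCc2ccccc2)c1
A7 | alternative 3 | 5,7-bis(benzyloxy)-4H-chromen-4-one | O=c1ccoc2cc(OCc3ccccc3)cc(OCc3ccccc3)c12
A8 | alternative 3 | (2S,2''S)-hexa-O-benzyl-3',3'''-binaringenin | O=C1C[C@@H](c2ccc(OCc3ccccc3)c(-c3cc([C@H]4Oc5cc(OCc6ccccc6)cc(OCc6ccccc6)c5C(=O)C4)ccc3OCc3ccccc3)c2)Oc2cc(OCc3ccccc3)cc(OCc3ccccc3)c21
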